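## The problem

Target 28 is 7-hydroxy-2-(4-hydroxyphenyl)-3,5,6,8-tetramethoxychromen-4-one, a flavone in which every carbon of ring A and C3 of ring C carries oxygen. It has no stereocentre, so the whole task is regiochemical: six oxygens must be placed, and O7 and O4′ must end as free phenols while O3, O5, O6 and O8 end as methyl ethers. The hardest distinction is between the neighbours O6 and O7, which sit in almost the same steric surroundings. The 4-pyranone is a vinylogous ester that opens at C2 with hot alkoxide or hydroxide, and the 5-methoxy group next to the carbonyl is cleaved by chelating Lewis acids, so late steps must avoid both. The electron-rich tetra- and pentaoxygenated benzenes, and any 6,7-catechol on the way, oxidise easily to quinones. The feature that opens the key step is that O1 and the acyl carbon C4 sit on the adjacent ring A carbons C8a and C4a, each flanked by a methoxy group (C8 and C5), which is the footprint of an aryne that has been difunctionalised across its triple bond. If O6 and O7 carry the same group, this aryne is symmetric and the addition has no orientation to choose. The two oxygens can be told apart afterwards, because the 7-hydroxyl is para to the C4 carbonyl and clearly more acidic than the 6-hydroxyl.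

## Retrosynthesis

**28 from 27.** The last bonds cut are the two O–CH2Ph bonds at O7 and O4′. These are the two free phenols of 28 and also the two most acidic hydroxyls of any partly protected precursor, so benzyl ethers can be put on exactly these positions and removed by neutral hydrogenolysis. The precursor is the dibenzyl ether 27; the forward step only asks that methyl ethers and the pyranone survive H2 over Pd/C.

**27 from 26, 25 and 24.** Cutting the O6–CH3 bond gives the 6-phenol 26. Compound 26 comes from the 6,7,4′-triol 25 by benzylation of the two acidic hydroxyls with two equivalents of benzyl bromide 5, and 25 from the tribenzyl ether 24 by hydrogenolysis. This detour costs four steps, but it is the price of keeping O6 and O7 identical up to the key step. A direct selective 6-O-methylation of 25 would run against the acidity order. The forward benzylation must stop after two alkylations.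

**24 from 23 and 20.** The C3–O bond is cut next. In flavone 20, C3–H is the only C–H on the chromone core and lies next to the carbonyl, so it can be lithiated, borylated and oxidised to flavonol 23, which is then methylated to 24. Bringing O3 in with the three-carbon partner would require a non-alkynyl acid and would leave the known ground of the key step. The forward step asks that the 3-lithio species does not open ring C before it is trapped.

**20 from 14 and 17 (key disconnection).** Three bonds are cut at once: O1–C8a, C4–C4a and O1–C2. The classical cut at C4–C4a alone would need a Friedel–Crafts or Fries acylation of a pentaoxygenated phenol under Lewis acid, followed by separate steps to build ring C. Here ring C is removed in one operation, leaving the symmetric aryne 18, released from the 2-silylaryl triflate 14, and the arylpropiolic acid 17. A 38-carbon flavone falls into a hexasubstituted benzene and a one-step acid. The forward reaction must favour acyl transfer to the aryl anion over its protonation.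

**17 from 15.** The C–CO2H bond is cut; the acid comes from the commercial alkyne 15 by carboxylation of its acetylide.

**14 from 11.** The C–Si and O–S bonds are cut. Silicon is delivered from oxygen to carbon by a retro-Brook shift after bromine–lithium exchange, and the phenoxide is trapped as the triflate. This needs the ortho-bromophenol 11 and places the silyl and triflate groups on the only two ring carbons that do not carry an ether.

**11 from 10, 7 and 6.** The C–Br bond of 11 is cut to phenol 10, whose single free ring position is ortho to the hydroxyl. The C–OH bond of 10 is cut through bromide 7 (exchange, borylation, oxidation), because direct deprotonation of the benzyl ether 6 with alkyllithium would risk benzylic metalation. Bromide 7 comes from the symmetric tetraether 6, whose two ring C–H positions are equivalent.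

**6 from 4, 5, 2 and 1.** The two O–benzyl bonds are cut to catechol 4 and two equivalents of benzyl bromide 5. Catechol 4 comes from salicylaldehyde 2 by Dakin oxidation, and 2 from commercial 2,5-dimethoxyphenol 1 by ortho-formylation. Compound 1 already holds the two para-disposed methoxy groups (the later O5 and O8) and one of the two inner oxygens.

## Roads not taken

**Alternative 1:** The cut is at the C6–O and C8–O bonds. Kaempferol A3 would be taken to 7-benzyloxy-2-[4-(benzyloxy)phenyl]-6,8-dibromo-3,5-dimethoxychromen-4-one A2, and NaOMe with CuBr would replace both bromines to give A1, which is the same compound as 27; hydrogenolysis then gives 28.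
- Merits: A3 already contains rings B and C and four of the six oxygens. The route is about six steps, and Ullmann-type methoxylation of bromoflavones is established.
- Weak points: two substitutions must both go to completion at carbons that each lie between two oxygen substituents. They run in hot methoxide, which can open the pyranone at C2 and exchange the 7-benzyloxy group (a vinylogous ester). Reductive loss of one bromine would give mono-methoxy products that differ from A1 by a single OMe. The dibromination is only reliable while the 5- and 7-hydroxyls are free, after which a 5-hydroxyl wedged between bromine and carbonyl must be methylated.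
- Comparison: in step count this road is clearly better, by roughly nine steps. The chosen plan sets against it that every ring A oxygen is in place before the heterocycle exists, that the pyranone never meets a hot alkoxide, and that no step requires a double conversion on the most advanced intermediate.

**Alternative 2:** The cut is at C8–C8a, with ring A built on a pyranone. The metalated form of bromopyranone A7 would add to the mixed squarate A6, and O-methylation would give cyclobutenone A5 (racemic). Heating A5 would open it to a dienylketene that closes onto the free pyranone CH next to oxygen (Moore rearrangement), giving A4 with a 7-tert-butoxy group and a free 8-hydroxyl.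
- Merits: all four ring A oxygens are differentiated in one operation, so the four-step O6/O7 detour of the chosen plan disappears. The route is convergent.
- Weak points: a 5-metalated 4-pyranone with a free C6–H is a fragile nucleophile. Which squarate carbonyl is attacked depends only on the steric difference between methoxy and tert-butoxy, and the wrong choice swaps O6 and O7. The tert-butyl ether can lose isobutene at the thermolysis temperature. Electrocyclisation onto a pyranone double bond has little precedent.
- Comparison: the road is more elegant in oxygen differentiation, but it rests on two weakly precedented events, whereas the key step of the chosen plan is a known reaction type applied to a new aryne.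

**Alternative 3:** The cut is at O1–C2, by demethylative iodocyclisation. The arene A10 (3-benzyloxy-1,2,4,5-tetramethoxybenzene) would be lithiated at its only C–H and acylated with an activated derivative of acid 17 to give the symmetric ynone A9. ICl would then activate the alkyne, an ortho methoxy oxygen would attack C2, chloride would remove the methyl group, and C3 would take up iodine, giving A8. Copper-catalysed methoxylation of the C3–I bond would lead to A1 (identical with 27) and hydrogenolysis to 28.
- Merits: the unique oxygen O7 lies on the symmetry axis of A9, so O6 and O7 are differentiated from the start. Iodine at C3 is the handle for O3, and the endgame is two or three steps. Iodocyclisation of 2-methoxyaryl ynones is a known reaction type.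
- Weak points: ICl is a strong electrophile and oxidant. The pentaoxygenated ring of A9 is a hydroquinone ether open to oxidation, and the benzyloxy-bearing ring B can be iodinated ortho to oxygen. A10 needs a 2,3,5,6-tetramethoxyphenol that is not a catalogue compound. The iodide-to-methoxide exchange again exposes the pyranone to alkoxide.
- Comparison: in step count after the ring closure this road is ahead of the chosen plan. The chosen plan offers a three-bond union with direct precedent, no electrophilic halogen on the electron-rich rings, and C3 oxygenation through a boronate instead of an alkoxide substitution.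

Key step: step 9

Assumption: compounds 1, 5 and 15 are bought; 28 and all route intermediates are achiral, so their SMILES need no stereodescriptors.

## Route

Step 1
Reactants: 1 2,5-dimethoxyphenol
Product: 2 2-hydroxy-3,6-dimethoxybenzaldehyde
Conditions: MgCl2, Et3N, (CH2O)n, MeCN, reflux; aq HCl work-up
Reagents that add atoms: paraformaldehyde (as formaldehyde), C=O
Why: Magnesium-phenoxide-directed ortho-formylation (Casnati–Skattebøl reaction) delivers formaldehyde only ortho to the phenol oxygen, and C6 is the single free ortho carbon; a second formaldehyde takes up the hydride, so the aldehyde forms directly.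

Step 2
Reactants: 2 2-hydroxy-3,6-dimethoxybenzaldehyde
Product: 4 3,6-dimethoxybenzene-1,2-diol, via 2-hydroxy-3,6-dimethoxyphenyl formate 3 (not isolated)
Conditions: 30% H2O2, aq NaOH, THF, 0 °C to rt, under N2; aq HCl
Reagents that add atoms: hydrogen peroxide, OO
Why: Dakin oxidation: hydroperoxide adds to the ortho-hydroxy aldehyde, the electron-rich aryl group migrates to oxygen and formate 3 is hydrolysed in the basic medium; air is excluded because catechol 4 oxidises easily, and it is used at once.

Step 3
Reactants: 4 3,6-dimethoxybenzene-1,2-diol; 5 benzyl bromide (first equivalent)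
Product: 6 2,3-bis(benzyloxy)-1,4-dimethoxybenzene
Conditions: BnBr (2.2 equiv in all), K2CO3, degassed DMF, rt to 50 °C, N2
Reagents that add atoms: benzyl bromide (second equivalent of 5), BrCc1ccccc1
Why: Twofold Williamson etherification of the catechol, which consumes two equivalents of benzyl bromide, one for each hydroxyl; the two equal benzyl ethers keep the ring symmetric, which the key step requires.

Step 4
Reactants: 6 2,3-bis(benzyloxy)-1,4-dimethoxybenzene
Product: 7 2,3-bis(benzyloxy)-5-bromo-1,4-dimethoxybenzene
Conditions: NBS (1.0 equiv), MeCN, 0 °C to rt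
Reagents that add atoms: N-bromosuccinimide, O=C1CCC(=O)N1Br
Why: Electrophilic aromatic bromination; the tetraalkoxy ring is far more nucleophilic than the benzyl phenyl rings, its two C–H positions are equivalent, and the first bromine slows the second, so one equivalent should stop at 7.

Step 5
Reactants: 7 2,3-bis(benzyloxy)-5-bromo-1,4-dimethoxybenzene
Product: 10 3,4-bis(benzyloxy)-2,5-dimethoxyphenol, via aryllithium 8 (not isolated), via dimethyl arylboronate 9 (not isolated)
Conditions: n-BuLi, THF, −78 °C; B(OMe)3, −78 °C to rt; AcOH, 30% H2O2, 0 °C to rt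
Reagents that add atoms: trimethyl borate, COB(OC)OC (its atoms stay only in 9); hydrogen peroxide, OO
Why: Bromine–lithium exchange at −78 °C is faster than deprotonation of the benzylic CH2 groups, and aryllithium 8 is trapped as boronate 9, which is oxidised with the oxygen entering at the carbon that carried boron (aryllithium borylation–oxidation).

Step 6
Reactants: 10 3,4-bis(benzyloxy)-2,5-dimethoxyphenol
Product: 11 4,5-bis(benzyloxy)-2-bromo-3,6-dimethoxyphenol
Conditions: NBS (1.0 equiv), CH2Cl2, −78 to 0 °C
Reagents that add atoms: N-bromosuccinimide, O=C1CCC(=O)N1Br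
Why: Electrophilic ortho-bromination of a phenol; the only unsubstituted ring carbon is ortho to the hydroxyl, and one equivalent of NBS in dry solvent at low temperature limits oxidation of the electron-rich ring.

Step 7
Reactants: 11 4,5-bis(benzyloxy)-2-bromo-3,6-dimethoxyphenol
Product: 14 4,5-bis(benzyloxy)-3,6-dimethoxy-2-(trimethylsilyl)phenyl trifluoromethanesulfonate, via aryl trimethylsilyl ether 12 (not isolated), via lithium 2-(trimethylsilyl)phenoxide 13 (not isolated)
Conditions: (Me3Si)2NH, THF, 70 °C, then concentrate; n-BuLi, THF, −100 to −78 °C; Tf2O, −100 °C to rt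
Reagents that add atoms: hexamethyldisilazane, C[Si](C)(C)N[Si](C)(C)C; trifluoromethanesulfonic anhydride, O=S(=O)(OS(=O)(=O)C(F)(F)F)C(F)(F)F
Why: After O-silylation, bromine–lithium exchange triggers the 1,3 oxygen-to-carbon silyl shift (retro-Brook rearrangement), driven by formation of lithium phenoxide 13, which Tf2O traps; this is the standard way to 2-silylaryl triflates from ortho-bromophenols.

Step 8
Reactants: 15 1-(benzyloxy)-4-ethynylbenzene
Product: 17 3-[4-(benzyloxy)phenyl]prop-2-ynoic acid, via lithium acetylide 16 (not isolated)
Conditions: n-BuLi, THF, −78 °C; CO2, −78 °C to rt; aq HCl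
Reagents that add atoms: carbon dioxide, O=C=O
Why: Deprotonation of the terminal alkyne and carboxylation of the lithium acetylide; the benzyl ether is inert to both.

Step 9
Reactants: 14 4,5-bis(benzyloxy)-3,6-dimethoxy-2-(trimethylsilyl)phenyl trifluoromethanesulfonate; 17 3-[4-(benzyloxy)phenyl]prop-2-ynoic acid
Product: 20 6,7-bis(benzyloxy)-2-[4-(benzyloxy)phenyl]-5,8-dimethoxychromen-4-one, via aryne 18 (not isolated), via 2-hydroxyaryl ynone 19 (not isolated)
Conditions: 14 (1.0 equiv), 17 (1.5 equiv), CsF (4 equiv), THF, 125 °C, sealed tube
Reagents that add atoms: none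
Why: Fluoride attacks silicon in 14 and triflate leaves, giving the symmetric aryne 18; the cesium carboxylate of 17 adds through oxygen to either of the two equivalent aryne carbons (the later C8a). The aryl anion formed at the later C4a, stabilised by the flanking methoxy group, attacks the neighbouring ester carbonyl through a four-membered alkoxide, which opens to the ortho-acyl phenoxide of 19; the aryne has thereby inserted into the C–O bond of the acid. The phenoxide then adds to the β-carbon of the ynone in a 6-endo-dig oxa-Michael closure of ring C, and protonation at C3 gives 20. The closest known reaction type is the fluoride-induced insertion of arynes into the carbon–oxygen bond of carboxylic acids, which turns arylpropiolic acids into flavones under these conditions. No stereocentre is formed. The selectivity needed is acyl transfer over protonation of the aryl anion, which would stop at the aryl propiolate; the carbonyl held next to the anion, the aprotic medium and the high temperature favour transfer. Orientation is not an issue because the two inner benzyloxy groups make both aryne carbons equivalent.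

Step 10
Reactants: 20 6,7-bis(benzyloxy)-2-[4-(benzyloxy)phenyl]-5,8-dimethoxychromen-4-one
Product: 23 6,7-bis(benzyloxy)-2-[4-(benzyloxy)phenyl]-3-hydroxy-5,8-dimethoxychromen-4-one, via 3-lithioflavone 21 (not isolated), via flavon-3-ylboronate 22 (not isolated)
Conditions: LiN(iPr)2, THF, −78 °C; B(OMe)3, −78 to 0 °C; AcOH, 30% H2O2, 0 °C to rt
Reagents that add atoms: trimethyl borate, COB(OC)OC (its atoms stay only in 22); hydrogen peroxide, OO
Why: C3–H is the only ring C–H of the chromone and lies next to the carbonyl, so the amide base removes it at −78 °C (C3 lithiation of flavones); borate trapping and oxidation of the C–B bond give the flavonol. The low temperature keeps 21 from opening to the ynone phenoxide.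

Step 11
Reactants: 23 6,7-bis(benzyloxy)-2-[4-(benzyloxy)phenyl]-3-hydroxy-5,8-dimethoxychromen-4-one
Product: 24 6,7-bis(benzyloxy)-2-[4-(benzyloxy)phenyl]-3,5,8-trimethoxychromen-4-one
Conditions: MeI, K2CO3, DMF, rt
Reagents that add atoms: iodomethane, CI
Why: Williamson methylation of the 3-hydroxyl, the only free OH in the molecule; carbonate in DMF breaks its hydrogen bond to the C4 carbonyl.

Step 12
Reactants: 24 6,7-bis(benzyloxy)-2-[4-(benzyloxy)phenyl]-3,5,8-trimethoxychromen-4-one
Product: 25 6,7-dihydroxy-2-(4-hydroxyphenyl)-3,5,8-trimethoxychromen-4-one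
Conditions: H2 (1 atm), Pd/C, THF–MeOH, rt
Reagents that add atoms: none
Why: Hydrogenolysis of three benzyl aryl ethers; the tetrasubstituted C2=C3 bond of the 3-methoxyflavone and the methyl ethers are not reduced at one atmosphere and room temperature.

Step 13
Reactants: 25 6,7-dihydroxy-2-(4-hydroxyphenyl)-3,5,8-trimethoxychromen-4-one; 5 benzyl bromide (first equivalent)
Product: 26 7-(benzyloxy)-2-[4-(benzyloxy)phenyl]-6-hydroxy-3,5,8-trimethoxychromen-4-one
Conditions: BnBr (2.05 equiv in all), K2CO3 (2.2 equiv), degassed DMF, 0 °C to rt, Ar
Reagents that add atoms: benzyl bromide (second equivalent of 5), BrCc1ccccc1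
Why: Acidity-controlled Williamson benzylation: the 7-OH (para to the C4 carbonyl) and the 4′-OH (conjugated to it through C2=C3) are ionised by carbonate before the 6-OH, which is meta to the carbonyl and, once O7 is benzylated, flanked by two ether groups. Two equivalents of benzyl bromide, one for each of these hydroxyls, should therefore stop at 26.

Step 14
Reactants: 26 7-(benzyloxy)-2-[4-(benzyloxy)phenyl]-6-hydroxy-3,5,8-trimethoxychromen-4-one
Product: 27 7-(benzyloxy)-2-[4-(benzyloxy)phenyl]-3,5,6,8-tetramethoxychromen-4-one
Conditions: MeI, K2CO3, DMF, 40 °C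
Reagents that add atoms: iodomethane, CI
Why: Williamson methylation of the remaining hindered 6-hydroxyl; iodomethane is small enough to reach an oxygen flanked on both sides.

Step 15
Reactants: 27 7-(benzyloxy)-2-[4-(benzyloxy)phenyl]-3,5,6,8-tetramethoxychromen-4-one
Product: 28 7-hydroxy-2-(4-hydroxyphenyl)-3,5,6,8-tetramethoxychromen-4-one
Conditions: H2 (1 atm), Pd/C, EtOAc–MeOH, rt
Reagents that add atoms: none
Why: Hydrogenolysis of both benzyl ethers frees O7 and O4′ under neutral conditions that leave the four methyl ethers and the pyranone untouched.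

## Compound list

1 | 2,5-dimethoxyphenol | COc1ccc(OC)c(O)c1 | starting material
2 | 2-hydroxy-3,6-dimethoxybenzaldehyde | COc1ccc(OC)c(O)c1C=O | intermediate
3 | 2-hydroxy-3,6-dimethoxyphenyl formate | COc1ccc(OC)c(O)c1OC=O | intermediate
4 | 3,6-dimethoxybenzene-1,2-diol | COc1ccc(OC)c(O)c1O | intermediate
5 | benzyl bromide | BrCc1ccccc1 | starting material
6 | 2,3-bis(benzyloxy)-1,4-dimethoxybenzene | COc1ccc(OC)c(OCc2ccccc2)c1OCc1ccccc1 | intermediate
7 | 2,3-bis(benzyloxy)-5-bromo-1,4-dimethoxybenzene | COc1cc(Br)c(OC)c(OCc2ccccc2)c1OCc1ccccc1 | intermediate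
8 | [3,4-bis(benzyloxy)-2,5-dimethoxyphenyl]lithium | [Li]c1cc(OC)c(OCc2ccccc2)c(OCc2ccccc2)c1OC | intermediate
9 | dimethyl [3,4-bis(benzyloxy)-2,5-dimethoxyphenyl]boronate | COB(OC)c1cc(OC)c(OCc2ccccc2)c(OCc2ccccc2)c1OC | intermediate
10 | 3,4-bis(benzyloxy)-2,5-dimethoxyphenol | COc1cc(O)c(OC)c(OCc2ccccc2)c1OCc1ccccc1 | intermediate
11 | 4,5-bis(benzyloxy)-2-bromo-3,6-dimethoxyphenol | COc1c(Br)c(O)c(OC)c(OCc2ccccc2)c1OCc1ccccc1 | intermediate
12 | [4,5-bis(benzyloxy)-2-bromo-3,6-dimethoxyphenoxy]trimethylsilane | COc1c(Br)c(O[Si](C)(C)C)c(OC)c(OCc2ccccc2)c1OCc1ccccc1 | intermediate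
13 | lithium 4,5-bis(benzyloxy)-3,6-dimethoxy-2-(trimethylsilyl)phenoxide | [Li+].[O-]c1c(OC)c(OCc2ccccc2)c(OCc2ccccc2)c(OC)c1[Si](C)(C)C | intermediate
14 | 4,5-bis(benzyloxy)-3,6-dimethoxy-2-(trimethylsilyl)phenyl trifluoromethanesulfonate | COc1c(OCc2ccccc2)c(OCc2ccccc2)c(OC)c(OS(=O)(=O)C(F)(F)F)c1[Si](C)(C)C | intermediate
15 | 1-(benzyloxy)-4-ethynylbenzene | C#Cc1ccc(OCc2ccccc2)cc1 | starting material
16 | lithium [4-(benzyloxy)phenyl]acetylide | [Li]C#Cc1ccc(OCc2ccccc2)cc1 | intermediate
17 | 3-[4-(benzyloxy)phenyl]prop-2-ynoic acid | O=C(O)C#Cc1ccc(OCc2ccccc2)cc1 | intermediate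
18 | 4,5-bis(benzyloxy)-3,6-dimethoxybenzyne (1,2-didehydrobenzene) | COC1=C(OCc2ccccc2)C(OCc2ccccc2)=C(OC)C#C1 | intermediate
19 | 1-[3,4-bis(benzyloxy)-6-hydroxy-2,5-dimethoxyphenyl]-3-[4-(benzyloxy)phenyl]prop-2-yn-1-one | COc1c(O)c(C(=O)C#Cc2ccc(OCc3ccccc3)cc2)c(OC)c(OCc2ccccc2)c1OCc1ccccc1 | intermediate
20 | 6,7-bis(benzyloxy)-2-[4-(benzyloxy)phenyl]-5,8-dimethoxychromen-4-one | COc1c(OCc2ccccc2)c(OCc2ccccc2)c(OC)c2c(=O)cc(-c3ccc(OCc4ccccc4)cc3)oc12 | intermediate
21 | {6,7-bis(benzyloxy)-2-[4-(benzyloxy)phenyl]-5,8-dimethoxy-4-oxochromen-3-yl}lithium | COc1c(OCc2ccccc2)c(OCc2ccccc2)c(OC)c2c(=O)c([Li])c(-c3ccc(OCc4ccccc4)cc3)oc12 | intermediate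
22 | dimethyl {6,7-bis(benzyloxy)-2-[4-(benzyloxy)phenyl]-5,8-dimethoxy-4-oxochromen-3-yl}boronate | COB(OC)c1c(-c2ccc(OCc3ccccc3)cc2)oc2c(OC)c(OCc3ccccc3)c(OCc3ccccc3)c(OC)c2c1=O | intermediate
23 | 6,7-bis(benzyloxy)-2-[4-(benzyloxy)phenyl]-3-hydroxy-5,8-dimethoxychromen-4-one | COc1c(OCc2ccccc2)c(OCc2ccccc2)c(OC)c2c(=O)c(O)c(-c3ccc(OCc4ccccc4)cc3)oc12 | intermediate
24 | 6,7-bis(benzyloxy)-2-[4-(benzyloxy)phenyl]-3,5,8-trimethoxychromen-4-one | COc1c(OCc2ccccc2)c(OCc2ccccc2)c(OC)c2c(=O)c(OC)c(-c3ccc(OCc4ccccc4)cc3)oc12 | intermediate
25 | 6,7-dihydroxy-2-(4-hydroxyphenyl)-3,5,8-trimethoxychromen-4-one | COc1c(O)c(O)c(OC)c2c(=O)c(OC)c(-c3ccc(O)cc3)oc12 | intermediate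
26 | 7-(benzyloxy)-2-[4-(benzyloxy)phenyl]-6-hydroxy-3,5,8-trimethoxychromen-4-one | COc1c(OCc2ccccc2)c(O)c(OC)c2c(=O)c(OC)c(-c3ccc(OCc4ccccc4)cc3)oc12 | intermediate
27 | 7-(benzyloxy)-2-[4-(benzyloxy)phenyl]-3,5,6,8-tetramethoxychromen-4-one | COc1c(OCc2ccccc2)c(OC)c(OC)c2c(=O)c(OC)c(-c3ccc(OCc4ccccc4)cc3)oc12 | intermediate
28 | 7-hydroxy-2-(4-hydroxyphenyl)-3,5,6,8-tetramethoxychromen-4-one | COc1c(O)c(OC)c2oc(-c3ccc(O)cc3)c(OC)c(=O)c2c1OC | target

## Step count and risks

Total: 15 steps. The longest linear sequence is 14 steps (1 to 28 through steps 1–7 and 9–15); step 8 is a one-step side branch.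

**Step 9 (key step).** The most likely failure is protonation of the aryl anion before it reaches the ester carbonyl, so that the carboxylate is only O-arylated without acyl transfer. The acidic proton of 17 and the crowding of the anion between a methoxy group and the ester both favour this. Decarboxylation of 17 at 125 °C and capture of the aryne by other nucleophiles would lower the return further. Fallback, setting out from phenol 10 and coming back at 20: iodination ortho to the hydroxyl with N-iodosuccinimide gives 4,5-bis(benzyloxy)-2-iodo-3,6-dimethoxyphenol F1. Carbonylative Sonogashira annulation of F1 with alkyne 15 (PdCl2(PPh3)2, CO, Et2NH, 120 °C) then builds the same hydroxyaryl ynone 19 with C4 coming from carbon monoxide, and the amine closes it to 20.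

**Step 10.** The 3-lithio species may open ring C by β-elimination of the C8a phenoxide (the reverse of the last event of step 9). Deprotonation may be incomplete, or the boronate next to the carbonyl may lose boron by protonation before it is oxidised. Fallback, setting out from 20 and coming back at 23: epoxidation of the C2=C3 bond with dimethyldioxirane in acetone–CH2Cl2 at 0 °C gives racemic 6,7-bis(benzyloxy)-2-[4-(benzyloxy)phenyl]-2,3-epoxy-5,8-dimethoxychroman-4-one F2. Acid-catalysed opening (TsOH, CH2Cl2) isomerises F2 to flavonol 23 without any organometallic intermediate.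

**Step 13.** Benzylation may run on to O6 or stop after O7, and the electron-rich 6,7-catechol phenoxide may be oxidised by air to an ortho-quinone in the basic medium. Over-alkylated material is 24 and can be returned to step 12. Fallback, setting out from 25 and coming back at 28: chloromethyl methyl ether with iPr2NEt in CH2Cl2 at 0 °C, where only the two most acidic phenols are ionised by the amine, gives 6-hydroxy-3,5,8-trimethoxy-7-(methoxymethoxy)-2-[4-(methoxymethoxy)phenyl]chromen-4-one F3. Methylation (MeI, K2CO3, DMF) gives 3,5,6,8-tetramethoxy-7-(methoxymethoxy)-2-[4-(methoxymethoxy)phenyl]chromen-4-one F4, and HCl in MeOH at 50 °C removes both acetals to give 28 without a second hydrogenolysis.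

**Step 6 (with step 7).** The N-bromo reagent may oxidise the pentaoxygenated phenol to a quinone, with loss of an ether group, instead of brominating the ring. In step 7 the silyl shift has to place silicon between two substituents. Fallback, setting out from 10 and coming back at 14: isopropyl isocyanate with Et3N gives 3,4-bis(benzyloxy)-2,5-dimethoxyphenyl N-isopropylcarbamate F5. N-silylation (Me3SiOTf, TMEDA) and carbamate-directed ortho-lithiation (n-BuLi, TMEDA, −78 °C) with Me3SiCl quench give 4,5-bis(benzyloxy)-3,6-dimethoxy-2-(trimethylsilyl)phenyl N-isopropylcarbamate F6. Cleavage of the carbamate with Et2NH and DBU in MeCN, followed by PhNTf2, gives triflate 14 without any electrophilic bromine.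

Further compounds

F1 | step 9 | 4,5-bis(benzyloxy)-2-iodo-3,6-dimethoxyphenol | COc1c(I)c(O)c(OC)c(OCc2ccccc2)c1OCc1ccccc1
F2 | step 10 | 6,7-bis(benzyloxy)-2-[4-(benzyloxy)phenyl]-2,3-epoxy-5,8-dimethoxychroman-4-one (racemic, cis-fused oxirane; one enantiomer drawn) | COc1c(OCc2ccccc2)c(OCc2ccccc2)c(OC)c2c1O[C@@]1(c3ccc(OCc4ccccc4)cc3)O[C@H]1C2=O
F3 | step 13 | 6-hydroxy-3,5,8-trimethoxy-7-(methoxymethoxy)-2-[4-(methoxymethoxy)phenyl]chromen-4-one | COCOc1ccc(-c2oc3c(OC)c(OCOC)c(O)c(OC)c3c(=O)c2OC)cc1
F4 | step 13 | 3,5,6,8-tetramethoxy-7-(methoxymethoxy)-2-[4-(methoxymethoxy)phenyl]chromen-4-one | COCOc1ccc(-c2oc3c(OC)c(OCOC)c(OC)c(OC)c3c(=O)c2OC)cc1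
F5 | step 6 | 3,4-bis(benzyloxy)-2,5-dimethoxyphenyl N-isopropylcarbamate | COc1cc(OC(=O)NC(C)C)c(OC)c(OCc2ccccc2)c1OCc1ccccc1
F6 | step 6 | 4,5-bis(benzyloxy)-3,6-dimethoxy-2-(trimethylsilyl)phenyl N-isopropylcarbamate | COc1c([Si](C)(C)C)c(OC(=O)NC(C)C)c(OC)c(OCc2ccccc2)c1OCc1ccccc1
A1 | alternative 1 | 7-(benzyloxy)-2-[4-(benzyloxy)phenyl]-3,5,6,8-tetramethoxychromen-4-one (identical with 27) | COc1c(OCc2ccccc2)c(OC)c2oc(-c3ccc(OCc4ccccc4)cc3)c(OC)c(=O)c2c1OC
A2 | alternative 1 | 7-(benzyloxy)-2-[4-(benzyloxy)phenyl]-6,8-dibromo-3,5-dimethoxychromen-4-one | COc1c(Br)c(OCc2ccccc2)c(Br)c2oc(-c3ccc(OCc4ccccc4)cc3)c(OC)c(=O)c12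
A3 | alternative 1 | kaempferol (3,5,7-trihydroxy-2-(4-hydroxyphenyl)chromen-4-one) | O=c1c(O)c(-c2ccc(O)cc2)oc2cc(O)cc(O)c12
A4 | alternative 2 | 2-[4-(benzyloxy)phenyl]-7-tert-butoxy-8-hydroxy-3,5,6-trimethoxychromen-4-one | COc1c(OC(C)(C)C)c(O)c2oc(-c3ccc(OCc4ccccc4)cc3)c(OC)c(=O)c2c1OC
A5 | alternative 2 | 2-[4-(benzyloxy)phenyl]-5-(3-tert-butoxy-1,2-dimethoxy-4-oxocyclobut-2-en-1-yl)-3-methoxypyran-4-one (racemic) | COC1=C(OC(C)(C)C)C(=O)C1(OC)c1coc(-c2ccc(OCc3ccccc3)cc2)c(OC)c1=O
A6 | alternative 2 | 3-tert-butoxy-4-methoxycyclobut-3-ene-1,2-dione | COC1=C(OC(C)(C)C)C(=O)C1=O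
A7 | alternative 2 | 2-[4-(benzyloxy)phenyl]-5-bromo-3-methoxypyran-4-one | COc1c(-c2ccc(OCc3ccccc3)cc2)occ(Br)c1=O
A8 | alternative 3 | 7-(benzyloxy)-2-[4-(benzyloxy)phenyl]-3-iodo-5,6,8-trimethoxychromen-4-one | COc1c(OCc2ccccc2)c(OC)c2oc(-c3ccc(OCc4ccccc4)cc3)c(I)c(=O)c2c1OC
A9 | alternative 3 | 1-[4-(benzyloxy)-2,3,5,6-tetramethoxyphenyl]-3-[4-(benzyloxy)phenyl]prop-2-yn-1-one | COc1c(OC)c(C(=O)C#Cc2ccc(OCc3ccccc3)cc2)c(OC)c(OC)c1OCc1ccccc1
A10 | alternative 3 | 3-(benzyloxy)-1,2,4,5-tetramethoxybenzene | COc1cc(OC)c(OC)c(OCc2ccccc2)c1OC
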